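**Retrosynthetic overview**
1. Alterbrassicicene C ⇐ trione 27 (C10 ketone) by exo-face hydride delivery.
2. Ring C (formed last) ⇐ bridged acid 24: the C3-ketone enolate (C4) is acylated by the (Z)-acrylate arm on C8 (C4–C5 bond).
3. Key step, 24 ⇐ 14 + 18: a β-lithioacrylate (β-acyl vinyl anion, d3) adds to the lactone carbonyl C8 (C7–C8 bond, two acceptor carbons joined); the oxocarbenium formed is then trapped by the C3 enol silane (C4–C8 bond), closing the oxa-bridged eight-membered ring.
4. 14 ⇐ iodo lactone 10 (C2 acylation, kinetic protonation at C11) ⇐ iodoenone 4 + silyl dienolate 8 (asymmetric vinylogous aldol–lactonisation sets C12).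
5. Ring order: ring A (from a cyclopentenone) → spiro δ-lactone (future tetrahydropyran) → pyranone ring and eight-membered carbocycle together → ring C.

Labels used below: C1 = ring-A alkene carbon bearing CH2OMe; C2 = other ring-A alkene carbon; C3 = ketone between C2 and C4; C4 = C(CH3) between the two ketones; C5 = cyclopentenone C=O; C6 = CH=; C7 = C(iPr)=; C8 = ether bridgehead in ring C; C9 = CH2; C10 = CHOH; C11 = CH(CH3); C12 = ether bridgehead in ring A; C13/C14 = ring-A CH2 next to C12/C1. Target = 4R,8R,10S,11S,12R.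

Assumption: the Tol-BINAP enantiomer is chosen to give the 12R spiro centre in step 5; diene 8 is drawn as the (1Z,3Z) isomer, its geometry being irrelevant because C11 is reset in step 6.

**Step 1**
Reactants: 1 3-ethoxycyclopent-2-en-1-one
Product: 3 3-(methoxymethyl)cyclopent-2-en-1-one, via lithium alkoxide adduct 2 (not isolated)
Conditions: Bu3SnCH2OMe, n-BuLi, THF, −78 °C; add 1; then 1 M HCl, rt
Reagents that add atoms: tributyl(methoxymethyl)stannane, COC[Sn](CCCC)(CCCC)CCCC
Why: Methoxymethyllithium from tin–lithium exchange adds 1,2 to the vinylogous ester and the acidic work-up hydrolyses the enol ether with allylic transposition to the 3-substituted enone (Stork–Danheiser transposition); no stereocentre.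

**Step 2**
Reactants: 3 3-(methoxymethyl)cyclopent-2-en-1-one
Product: 4 2-iodo-3-(methoxymethyl)cyclopent-2-en-1-one
Conditions: I2, pyridine, CH2Cl2, 0 °C → rt
Reagents that add atoms: iodine, II
Why: Pyridine-mediated α-iodination of the enone (addition–iodination–elimination) installs the C2 handle; no stereocentre.

**Step 3**
Reactants: 5 methyl 3-oxopentanoate
Product: 6 methyl (2E)-3-methoxypent-2-enoate
Conditions: HC(OMe)3, H2SO4 (cat.), MeOH, rt
Reagents that add atoms: trimethyl orthoformate, COC(OC)OC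
Why: Acid-catalysed ketalisation of the ketone and loss of methanol gives the β-methoxy enoate as the E isomer (enol ether formation from a β-keto ester).

**Step 4**
Reactants: 6 methyl (2E)-3-methoxypent-2-enoate
Product: 8 (1Z,3Z)-1,3-dimethoxy-1-(trimethylsilyloxy)penta-1,3-diene, via lithium dienolate 7 (not isolated)
Conditions: LDA, THF, −78 °C; TMSCl
Reagents that add atoms: chlorotrimethylsilane, C[Si](C)(C)Cl
Why: LDA removes the γ-proton of the β-alkoxy enoate and O-silylation of the extended enolate gives the Brassard-type silyl dienolate.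

**Step 5**
Reactants: 4 2-iodo-3-(methoxymethyl)cyclopent-2-en-1-one; 8 (1Z,3Z)-1,3-dimethoxy-1-(trimethylsilyloxy)penta-1,3-diene
Product: 10 (5R)-1-iodo-9-methoxy-2-(methoxymethyl)-10-methyl-6-oxaspiro[4.5]deca-1,8-dien-7-one (C10 epimers), via silyl aldolate 9 (not isolated)
Conditions: Cu(OTf)2 (10 mol%), Tol-BINAP (11 mol%, the enantiomer that delivers 12R), TBAT (20 mol%), THF, −20 °C → rt; then TFA (cat.), CH2Cl2, 0 °C
Reagents that add atoms: none
Why: Copper(I)–bisphosphine dienolate-catalysed asymmetric vinylogous Mukaiyama aldol at the γ-carbon of 8 followed by lactonisation is a known reaction type for unactivated ketones giving 6,6-disubstituted 5,6-dihydropyran-2-ones; the chiral copper dienolate selects the ketone face and sets C12 (R), while C11 forms as a mixture that step 6 resets.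

**Step 6**
Reactants: 10 (5R)-1-iodo-9-methoxy-2-(methoxymethyl)-10-methyl-6-oxaspiro[4.5]deca-1,8-dien-7-one (C10 epimers)
Product: 14 (5R,10S)-9-methoxy-2-(methoxymethyl)-10-methyl-1-propanoyl-6-oxaspiro[4.5]deca-1,8-dien-7-one, via lithium dienolate 11 (not isolated), via C2-lithio dienolate 12 (not isolated), via hemiaminal alkoxide 13 (not isolated)
Conditions: LDA (1.1 equiv), THF, −78 °C; t-BuLi (2.1 equiv), −100 °C; EtC(O)N(OMe)Me, −100 → −60 °C; AcOH, −78 °C
Reagents that add atoms: N-methoxy-N-methylpropanamide, CCC(=O)N(C)OC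
Why: γ-Deprotonation converts the lactone into a dienolate that survives iodine–lithium exchange, the C2 vinyllithium is acylated by the Weinreb amide, and kinetic protonation of the dienolate at C11 from the face away from the bulky C2 hemiaminal arm sets C11 (S, methyl cis to C2) from either epimer of 10 (dienolate masking, I–Li exchange, Weinreb ketone synthesis, kinetic protonation).

**Step 7**
Reactants: 15 3-methylbut-1-yne
Product: 17 4-methylpent-2-ynoic acid, via lithium acetylide 16 (not isolated)
Conditions: n-BuLi, THF, −78 °C; CO2; 1 M HCl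
Reagents that add atoms: carbon dioxide, O=C=O
Why: Deprotonation of the terminal alkyne and carboxylation of the acetylide.

**Step 8**
Reactants: 17 4-methylpent-2-ynoic acid
Product: 18 (2Z)-3-iodo-4-methylpent-2-enoic acid
Conditions: NaI, AcOH, 80 °C
Reagents that add atoms: sodium iodide, [Na+].[I-]
Why: Conjugate addition of iodide to the ynoic acid with anti protonation gives the (Z)-β-iodoacrylic acid (hydroiodination of a 2-alkynoic acid), which fixes C5 and the future C8 cis on C6=C7 as ring C requires.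

**Step 9 (key step)**
Reactants: 14 (5R,10S)-9-methoxy-2-(methoxymethyl)-10-methyl-1-propanoyl-6-oxaspiro[4.5]deca-1,8-dien-7-one; 18 (2Z)-3-iodo-4-methylpent-2-enoic acid
Product: 24 (2Z)-3-[(1R,8S,11S)-10-methoxy-4-(methoxymethyl)-7,11-dimethyl-6-oxo-12-oxatricyclo[6.3.1.0(1,5)]dodeca-4,9-dien-8-yl]-4-methylpent-2-enoic acid (C4 epimers), via lithium enolate 19 (not isolated), via dilithio acrylate 20 (not isolated), via trilithium hemiketalate 21 (not isolated), via pyrylium triflate 22 (not isolated), via silyl ester 23 (not isolated)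
Conditions: 14, LiHMDS (1.05 equiv), THF, −78 °C; 18, MeLi (1 equiv) then t-BuLi (2 equiv), THF, −100 °C; combine, −78 → −40 °C; TMSOTf (5 equiv), CH2Cl2, −78 → −20 °C; pH 5 buffer
Reagents that add atoms: none
Why: Proposed new method: the (Z)-β-lithioacrylate dianion 20 (a β-acyl vinyl anion, d3 synthon) adds once to the vinylogous-carbonate carbonyl C8 of 19, joining two acceptor carbons (C7 and C8) while C3 is masked as its own enolate and the carboxylate can neither lactonise nor over-add; TMSOTf then silylates the three oxyanions and ionises the hemiketal to the 4-methoxy-5,6-dihydropyrylium ion 22, and the C3 enol silane, held on the C2 arm of the spiro centre, attacks C8 in a 6-(enolendo)-exo closure that is only possible syn to C2, which sets C8 (C4 cis to C2 across the ether oxygen) and closes the oxa-bridged eight-membered ring, a Nazarov closure of the divinyl oxocarbenium being excluded because it would place an enol double bond at a bridgehead; the closest known reactions are organolithium additions to 4-methoxy-5,6-dihydropyran-2-ones giving 6-substituted dihydropyranones, carbonyl additions of β-lithioacrylate dianions, and silyl-triflate-promoted Mukaiyama additions of enol silanes to 4-siloxypyrylium ions at the carbon next to oxygen.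

**Step 10**
Reactants: 24 (2Z)-3-[(1R,8S,11S)-10-methoxy-4-(methoxymethyl)-7,11-dimethyl-6-oxo-12-oxatricyclo[6.3.1.0(1,5)]dodeca-4,9-dien-8-yl]-4-methylpent-2-enoic acid (C4 epimers)
Product: 27 10-oxo (C10 ketone) analogue of alterbrassicicene C (4R,8R,11R,12R), via acyl imidazole 25 (not isolated), via enol ether dione 26 (not isolated)
Conditions: CDI, THF, rt; LiHMDS (3.3 equiv), −78 → −20 °C; 1 M HCl, THF, 0 °C
Reagents that add atoms: water, O
Why: Intramolecular C-acylation (Claisen type, 5-(enolexo)-exo-trig) of the C3-ketone enolate by the acyl imidazole closes ring C as a near-planar cyclopentenone that can only be cis-fused to the pyranone ring, so C5 enters axially and both C4 epimers converge on 4R with the methyl equatorial; the imidazolide released is too weak a nucleophile to reverse the acylation, and cold dilute acid then hydrolyses the C10 enol ether without epimerising C11.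

**Step 11**
Reactants: 27 10-oxo (C10 ketone) analogue of alterbrassicicene C (4R,8R,11R,12R)
Product: 28 alterbrassicicene C
Conditions: NaBH4, MeOH–CH2Cl2, −78 °C
Reagents that add atoms: none
Why: The saturated C10 ketone is far more reactive than the hindered, conjugated C3 and C5 ketones, and hydride can only approach from the open exo face because the endo face is covered by the C2–C3–C4 bridge, which gives the endo 10S alcohol at a temperature where C11 does not epimerise (chemo- and diastereoselective borohydride reduction).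

**Compound list**
1 | 3-ethoxycyclopent-2-en-1-one | CCOC1=CC(=O)CC1 | starting material
2 | lithium 3-ethoxy-1-(methoxymethyl)cyclopent-2-en-1-olate (racemic 1,2-adduct, not isolated) | CCOC1=CC(COC)(O[Li])CC1 | intermediate
3 | 3-(methoxymethyl)cyclopent-2-en-1-one | COCC1=CC(=O)CC1 | intermediate
4 | 2-iodo-3-(methoxymethyl)cyclopent-2-en-1-one | COCC1=C(I)C(=O)CC1 | intermediate
5 | methyl 3-oxopentanoate | CCC(=O)CC(=O)OC | starting material
6 | methyl (2E)-3-methoxypent-2-enoate | CC/C(OC)=C\C(=O)OC | intermediate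
7 | lithium 1,3-dimethoxypenta-1,3-dien-1-olate (γ-deprotonated 6, same geometry as 8, not isolated) | CO/C(O[Li])=C/C(OC)=C/C | intermediate
8 | (1Z,3Z)-1,3-dimethoxy-1-(trimethylsilyloxy)penta-1,3-diene | CO/C(O[Si](C)(C)C)=C/C(OC)=C/C | intermediate
9 | methyl (2E)-4-[(1R)-2-iodo-3-(methoxymethyl)-1-(trimethylsilyloxy)cyclopent-2-en-1-yl]-3-methoxypent-2-enoate (C4 epimers, not isolated) | COCC1=C(I)[C@](CC1)(O[Si](C)(C)C)C(C)/C(OC)=C\C(=O)OC | intermediate
10 | (5R)-1-iodo-9-methoxy-2-(methoxymethyl)-10-methyl-6-oxaspiro[4.5]deca-1,8-dien-7-one (C10 epimers; spiro C5 = C12, C10 = C11) | COCC1=C(I)[C@]2(CC1)OC(=O)C=C(OC)C2C | intermediate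
11 | lithium (5R)-1-iodo-9-methoxy-2-(methoxymethyl)-10-methyl-6-oxaspiro[4.5]deca-1,7,9-trien-7-olate (not isolated) | COCC1=C(I)[C@]2(CC1)OC(O[Li])=CC(OC)=C2C | intermediate
12 | 1-lithio analogue of 11 (C2–Li in place of C2–I, same spatial arrangement at C12, not isolated) | COCC1=C([Li])[C@]2(CC1)OC(O[Li])=CC(OC)=C2C | intermediate
13 | dilithium adduct of 12 with N-methoxy-N-methylpropanamide (C3 hemiaminal alkoxide plus lactone dienolate, not isolated) | COCC1=C(C(O[Li])(CC)N(C)OC)[C@]2(CC1)OC(O[Li])=CC(OC)=C2C | intermediate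
14 | (5R,10S)-9-methoxy-2-(methoxymethyl)-10-methyl-1-propanoyl-6-oxaspiro[4.5]deca-1,8-dien-7-one (12R,11S) | COCC1=C(C(=O)CC)[C@]2(CC1)OC(=O)C=C(OC)[C@@H]2C | intermediate
15 | 3-methylbut-1-yne | CC(C)C#C | starting material
16 | (3-methylbut-1-yn-1-yl)lithium (not isolated) | CC(C)C#C[Li] | intermediate
17 | 4-methylpent-2-ynoic acid | CC(C)C#CC(=O)O | intermediate
18 | (2Z)-3-iodo-4-methylpent-2-enoic acid | OC(=O)/C=C(\I)C(C)C | intermediate
19 | lithium (Z)-enolate of 14 (C3–OLi, C3=C4, not isolated) | COCC1=C(/C(O[Li])=C/C)[C@]2(CC1)OC(=O)C=C(OC)[C@@H]2C | intermediate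
20 | lithium (2E)-3-lithio-4-methylpent-2-enoate (C–Li cis to CO2Li, geometry of 18 kept, not isolated) | [Li]OC(=O)/C=C(\[Li])C(C)C | intermediate
21 | trilithium C8 hemiketalate from 19 and 20 (C8 epimers, not isolated) | COCC1=C(/C(O[Li])=C/C)[C@]2(CC1)OC(O[Li])(/C(=C\C(=O)O[Li])C(C)C)C=C(OC)[C@@H]2C | intermediate
22 | C8 oxocarbenium (2-alkenyl-4-methoxy-5,6-dihydropyrylium) triflate carrying the C3 trimethylsilyl enol ether and the trimethylsilyl ester (not isolated) | COCC1=C(/C(O[Si](C)(C)C)=C/C)[C@]2(CC1)[O+]=C(/C(=C\C(=O)O[Si](C)(C)C)C(C)C)C=C(OC)[C@@H]2C.[O-]S(=O)(=O)C(F)(F)F | intermediate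
23 | trimethylsilyl ester of 24 (not isolated) | COCC1=C2C(=O)C(C)[C@]3(/C(=C\C(=O)O[Si](C)(C)C)C(C)C)C=C(OC)[C@H](C)[C@@]2(CC1)O3 | intermediate
24 | (2Z)-3-[(1R,8S,11S)-10-methoxy-4-(methoxymethyl)-7,11-dimethyl-6-oxo-12-oxatricyclo[6.3.1.0(1,5)]dodeca-4,9-dien-8-yl]-4-methylpent-2-enoic acid (labels: 12R, 8S, 11S, C4 epimers; 8S becomes 8R by CIP once ring C is closed) | COCC1=C2C(=O)C(C)[C@]3(/C(=C\C(=O)O)C(C)C)C=C(OC)[C@H](C)[C@@]2(CC1)O3 | intermediate
25 | 1-acylimidazole of 24 (not isolated) | COCC1=C2C(=O)C(C)[C@]3(/C(=C\C(=O)n4ccnc4)C(C)C)C=C(OC)[C@H](C)[C@@]2(CC1)O3 | intermediate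
26 | 27 with the C10 ketone as its C9=C10 methyl enol ether (4R,8R,11S,12R, not isolated) | COCC1=C2C(=O)[C@@]3(C)C(=O)C=C(C(C)C)[C@]34C=C(OC)[C@H](C)[C@@]2(CC1)O4 | intermediate
27 | 10-oxo (C10 ketone) analogue of alterbrassicicene C (4R,8R,11R,12R; 11R by CIP only, same arrangement as the target) | COCC1=C2C(=O)[C@@]3(C)C(=O)C=C(C(C)C)[C@]34CC(=O)[C@H](C)[C@@]2(CC1)O4 | intermediate
28 | alterbrassicicene C (4R,8R,10S,11S,12R) | COCC1=C2C(=O)[C@@]3(C)C(=O)C=C(C(C)C)[C@]34C[C@H](O)[C@H](C)[C@@]2(CC1)O4 | target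

**Totals**
Total step count: 11. Longest linear sequence: 7 steps (1 → 3 → 4 → 10 → 14 → 24 → 27 → 28; steps 1, 2, 5, 6, 9, 10, 11).

**Three steps most likely to fail**

Step 5 (reactivity and enantioselectivity of a hindered α-iodo enone ketone toward a γ-substituted copper dienolate). The fallback sets out from 4 and comes back at 10, as its single 10S epimer. A chiral 3,3'-dibromo-BINOL-catalysed (Z)-crotylboration of 4 with (Z)-crotyl-B(OiPr)2 (closed transition state, syn adduct) gives (1R)-1-[(2S)-but-3-en-2-yl]-2-iodo-3-(methoxymethyl)cyclopent-2-en-1-ol F1. Tsuji–Wacker oxidation (PdCl2, CuCl, O2, DMF–H2O) gives the β-hydroxy ketone (3R)-3-[(1R)-1-hydroxy-2-iodo-3-(methoxymethyl)cyclopent-2-en-1-yl]butan-2-one F2. LiHMDS then ClCO2Me gives the carbonate (1R)-2-iodo-3-(methoxymethyl)-1-[(2R)-3-oxobutan-2-yl]cyclopent-2-en-1-yl methyl carbonate F3. LiHMDS (kinetic methyl enolate) closes it by intramolecular Claisen condensation to the β-keto lactone (5R,10R)-1-iodo-2-(methoxymethyl)-10-methyl-6-oxaspiro[4.5]dec-1-ene-7,9-dione F4, and Me2SO4/K2CO3 O-methylation returns 10.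

Step 6 (acylation of a hindered vinyllithium and face selectivity of the C11 protonation). The fallback sets out from 10 and comes back at 14, separating the two tasks and avoiding strong base in the acylation. LDA then AcOH at −78 °C, with the iodine-bearing arm as the shield, gives the single epimer (5R,10S)-1-iodo-9-methoxy-2-(methoxymethyl)-10-methyl-6-oxaspiro[4.5]deca-1,8-dien-7-one F5. Nozaki–Hiyama–Kishi coupling with propanal (CrCl2, cat. NiCl2, DMF) gives the allylic alcohol (5R,10S)-1-(1-hydroxypropyl)-9-methoxy-2-(methoxymethyl)-10-methyl-6-oxaspiro[4.5]deca-1,8-dien-7-one F6, and Dess–Martin oxidation gives 14.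

Step 9 (the one-pot addition/ionisation/cyclisation; attack at C10 instead of C8 or failure of the cation capture). The fallback sets out from 14 and comes back at 27, replacing the cation cascade by an isolated pyranone and a conjugate addition. Enolate 19 and reagent 20 are combined as before, but quenching into aqueous HCl gives the dihydropyranone (2Z)-3-[(5R,10R)-2-(methoxymethyl)-10-methyl-9-oxo-1-propanoyl-6-oxaspiro[4.5]deca-1,7-dien-7-yl]-4-methylpent-2-enoic acid F7 (possibly as its ring-chain butenolide tautomer). TMSCHN2 gives the methyl ester of F7 F8. TBSOTf/Et3N (soft enolisation of the propanoyl group and O-silylation of the pyranone, intramolecular Mukaiyama–Michael addition) gives the methyl ester of 24 carrying a C10 tert-butyldimethylsilyl enol ether in place of the methyl enol ether F9. LDA (Dieckmann-type closure onto the ester) followed by 1 M HCl gives 27.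

**Further compounds**
F1 | step 5 | (1R)-1-[(2S)-but-3-en-2-yl]-2-iodo-3-(methoxymethyl)cyclopent-2-en-1-ol | COCC1=C(I)[C@@](O)(CC1)[C@@H](C)C=C
F2 | step 5 | (3R)-3-[(1R)-1-hydroxy-2-iodo-3-(methoxymethyl)cyclopent-2-en-1-yl]butan-2-one | COCC1=C(I)[C@@](O)(CC1)[C@@H](C)C(C)=O
F3 | step 5 | (1R)-2-iodo-3-(methoxymethyl)-1-[(2R)-3-oxobutan-2-yl]cyclopent-2-en-1-yl methyl carbonate | COCC1=C(I)[C@@](OC(=O)OC)(CC1)[C@@H](C)C(C)=O
F4 | step 5 | (5R,10R)-1-iodo-2-(methoxymethyl)-10-methyl-6-oxaspiro[4.5]dec-1-ene-7,9-dione | COCC1=C(I)[C@]2(CC1)OC(=O)CC(=O)[C@@H]2C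
F5 | step 6 | (5R,10S)-1-iodo-9-methoxy-2-(methoxymethyl)-10-methyl-6-oxaspiro[4.5]deca-1,8-dien-7-one | COCC1=C(I)[C@]2(CC1)OC(=O)C=C(OC)[C@@H]2C
F6 | step 6 | (5R,10S)-1-(1-hydroxypropyl)-9-methoxy-2-(methoxymethyl)-10-methyl-6-oxaspiro[4.5]deca-1,8-dien-7-one (carbinol epimers) | COCC1=C(C(O)CC)[C@]2(CC1)OC(=O)C=C(OC)[C@@H]2C
F7 | step 9 | (2Z)-3-[(5R,10R)-2-(methoxymethyl)-10-methyl-9-oxo-1-propanoyl-6-oxaspiro[4.5]deca-1,7-dien-7-yl]-4-methylpent-2-enoic acid | COCC1=C(C(=O)CC)[C@]2(CC1)OC(/C(=C\C(=O)O)C(C)C)=CC(=O)[C@@H]2C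
F8 | step 9 | methyl ester of F7 | COCC1=C(C(=O)CC)[C@]2(CC1)OC(/C(=C\C(=O)OC)C(C)C)=CC(=O)[C@@H]2C
F9 | step 9 | methyl ester of 24 carrying a C10 tert-butyldimethylsilyl enol ether in place of the methyl enol ether (C4 epimers) | COCC1=C2C(=O)C(C)[C@]3(/C(=C\C(=O)OC)C(C)C)C=C(O[Si](C)(C)C(C)(C)C)[C@H](C)[C@@]2(CC1)O3
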